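**Assumption:** the target is taken exactly as drawn in the SMILES: (S) at the carbinol carbon (priorities O > C(=CH2)Ar > CH2 > H) and a (Z)-2-methylbut-2-enoate (angelate) ester.

## Retrosynthetic overview

1. The quinone is unveiled last by CAN oxidative demethylation of the 2,3,5-trimethoxy-4-methylphenyl arene 20; the angelate C–O bond comes from (S)-alcohol 17 and angelic acid 18.
2. The prenyl terminus comes from cross-metathesis of allyl carbinol 16 with 2-methyl-2-butene.
3. The key C3–C4 bond and the only stereocentre come from a reagent-controlled asymmetric carbonyl allylation (Brown) of 2-arylacrolein 12 with the allyl fragment 13.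
4. Acrolein 12 comes from Mannich α-methylenation of arylacetaldehyde 10, which comes from benzaldehyde 8 by C1 homologation; 8 is built from 2,6-dimethoxytoluene 1 by Vilsmeier, Dakin, ortho-formylation and O-methylation.
5. Rings: none is constructed; the six-membered carbocycle of 1 is carried through and only oxidised to the quinone in the final step.

## Route

Step 1
Reactants: 1 2,6-dimethoxytoluene
Product: 3 2,4-dimethoxy-3-methylbenzaldehyde, via aryl iminium chloride 2 (not isolated)
Conditions: POCl3 (1.5 equiv), DMF, 0 → 80 °C; then ice/H2O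
Reagents that add atoms: DMF, CN(C)C=O; water, O
Why: Vilsmeier–Haack formylation attacks the only strongly activated position (ortho to one OMe and para to the other, C3 and C5 being equivalent by symmetry), and the iminium salt is hydrolysed to the aldehyde on work-up.

Step 2
Reactants: 3 2,4-dimethoxy-3-methylbenzaldehyde
Product: 5 2,4-dimethoxy-3-methylphenol, via aryl formate 4 (not isolated)
Conditions: mCPBA, CH2Cl2, 0 °C → rt; then NaOH, MeOH/H2O, rt; neutralise
Reagents that add atoms: mCPBA, OOC(=O)c1cccc(Cl)c1
Why: Baeyer–Villiger (Dakin-type) oxidation in which the electron-rich o,p-dimethoxyaryl group migrates in preference to H, the resulting formate being saponified in the same pot.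

Step 3
Reactants: 5 2,4-dimethoxy-3-methylphenol
Product: 7 2-hydroxy-3,5-dimethoxy-4-methylbenzaldehyde, via salicyl alcohol 6 (not isolated)
Conditions: MgCl2, Et3N, (CH2O)n, MeCN, reflux; then 1 M HCl
Reagents that add atoms: paraformaldehyde (as formaldehyde), C=O
Why: Casnati–Skattebøl ortho-formylation, in which the magnesium phenoxide delivers formaldehyde only to the single free ortho position (para to the ring methyl) and the benzylic alkoxide is oxidised by a second formaldehyde through Oppenauer-type hydride transfer.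

Step 4
Reactants: 7 2-hydroxy-3,5-dimethoxy-4-methylbenzaldehyde
Product: 8 2,3,5-trimethoxy-4-methylbenzaldehyde
Conditions: MeI, K2CO3, DMF, rt
Reagents that add atoms: iodomethane, CI
Why: Williamson O-methylation of the acidic salicylaldehyde phenol completes the protected hydroquinone pattern (OMe para pair at C2/C5 plus the OMe at C3 that is kept).

Step 5
Reactants: 8 2,3,5-trimethoxy-4-methylbenzaldehyde
Product: 9 1-(2-methoxyethenyl)-2,3,5-trimethoxy-4-methylbenzene (E/Z mixture)
Conditions: Ph3P(Cl)CH2OMe, KOtBu, THF, 0 °C → rt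
Reagents that add atoms: (methoxymethyl)triphenylphosphonium chloride, COC[P+](c1ccccc1)(c1ccccc1)c1ccccc1.[Cl-]
Why: Wittig olefination of a non-enolisable aldehyde with the methoxymethylene ylide gives the one-carbon homologue as an enol ether whose geometry is irrelevant.

Step 6
Reactants: 9 1-(2-methoxyethenyl)-2,3,5-trimethoxy-4-methylbenzene
Product: 10 2-(2,3,5-trimethoxy-4-methylphenyl)acetaldehyde
Conditions: 2 M HCl, THF, 50 °C; crude product used directly
Reagents that add atoms: water, O
Why: Acid-catalysed enol ether hydrolysis (protonation to the oxocarbenium ion, then hemiacetal collapse) releases the arylacetaldehyde, which is carried on crude because it is prone to aldol condensation and air oxidation.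

Step 7
Reactants: 10 2-(2,3,5-trimethoxy-4-methylphenyl)acetaldehyde
Product: 12 2-(2,3,5-trimethoxy-4-methylphenyl)prop-2-enal, via Mannich base 11 (not isolated)
Conditions: Me2N=CH2+ I− (Eschenmoser's salt), Et3N, CH2Cl2, rt; store cold, use promptly
Reagents that add atoms: Eschenmoser's salt, C=[N+](C)C.[I-]
Why: Mannich aminomethylation of the enolisable aldehyde followed by E1cB loss of dimethylamine (α-methylenation) gives the 2-arylacrolein.

Step 8 (key step)
Reactants: 12 2-(2,3,5-trimethoxy-4-methylphenyl)prop-2-enal; 13 allylmagnesium bromide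
Product: 16 (3S)-2-(2,3,5-trimethoxy-4-methylphenyl)hexa-1,5-dien-3-ol, via B-allyldiisopinocampheylborane 14 (not isolated), via borinate ester 15 (not isolated)
Conditions: (−)-Ipc2BOMe [from (+)-α-pinene], 13, Et2O, 0 °C → rt; then 12, −78 °C; then 3 M NaOH, 30% H2O2, rt
Reagents that add atoms: none
Why: Brown asymmetric allylboration (intermolecular carbonyl allylation) through a closed chair Zimmerman–Traxler transition state in which the (+)-α-pinene-derived Ipc groups direct allyl to the Si face of the aldehyde, giving the (S)-carbinol (same facial sense as PhCHO → (S)-1-phenylbut-3-en-1-ol) with exclusive 1,2-addition.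

Step 9
Reactants: 16 (3S)-2-(2,3,5-trimethoxy-4-methylphenyl)hexa-1,5-dien-3-ol
Product: 17 (3S)-6-methyl-2-(2,3,5-trimethoxy-4-methylphenyl)hepta-1,5-dien-3-ol
Conditions: Grubbs II (5 mol%), 2-methyl-2-butene/CH2Cl2, 40 °C
Reagents that add atoms: 2-methyl-2-butene, CC=C(C)C
Why: Olefin cross-metathesis engages only the monosubstituted alkene (the 1,1-disubstituted aryl alkene is too hindered) and excess 2-methyl-2-butene caps it as the trisubstituted prenyl group, leaving the stereocentre untouched.

Step 10
Reactants: 17 (3S)-6-methyl-2-(2,3,5-trimethoxy-4-methylphenyl)hepta-1,5-dien-3-ol; 18 angelic acid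
Product: 20 (3S)-6-methyl-2-(2,3,5-trimethoxy-4-methylphenyl)hepta-1,5-dien-3-yl (Z)-2-methylbut-2-enoate, via mixed anhydride 19 (not isolated)
Conditions: 18, 2,4,6-Cl3C6H2COCl, Et3N, toluene, rt; then 17, 75 °C (no DMAP)
Reagents that add atoms: none
Why: Yamaguchi-type esterification in which the alcohol attacks the unhindered angeloyl carbonyl of the mixed anhydride, and omitting a nucleophilic catalyst avoids addition–elimination isomerisation to the tiglate; the carbinol C–O bond is not broken, so (S) is retained.

Step 11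
Reactants: 20 (3S)-6-methyl-2-(2,3,5-trimethoxy-4-methylphenyl)hepta-1,5-dien-3-yl (Z)-2-methylbut-2-enoate
Product: 21 (3S)-2-(5-methoxy-4-methyl-3,6-dioxocyclohexa-1,4-dien-1-yl)-6-methylhepta-1,5-dien-3-yl (Z)-2-methylbut-2-enoate (target)
Conditions: CAN (2.5 equiv), MeCN/H2O (2:1), 0 °C, 20 min
Reagents that add atoms: water, O
Why: CAN oxidative demethylation converts the para-related OMe pair into the p-quinone (the third OMe stays as the vinylogous ester), and the short, cold reaction spares the alkenes, the allylic ester and the stereocentre.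

## Compound list

1 | 2,6-dimethoxytoluene (1,3-dimethoxy-2-methylbenzene) | COc1cccc(OC)c1C | starting material
2 | N-[(2,4-dimethoxy-3-methylphenyl)methylidene]-N-methylmethanaminium chloride (formed in situ) | C[N+](C)=Cc1ccc(OC)c(C)c1OC.[Cl-] | intermediate
3 | 2,4-dimethoxy-3-methylbenzaldehyde | O=Cc1ccc(OC)c(C)c1OC | intermediate
4 | 2,4-dimethoxy-3-methylphenyl formate (formed in situ) | O=COc1ccc(OC)c(C)c1OC | intermediate
5 | 2,4-dimethoxy-3-methylphenol | Oc1ccc(OC)c(C)c1OC | intermediate
6 | 6-(hydroxymethyl)-2,4-dimethoxy-3-methylphenol (formed in situ as its magnesium phenoxide) | OCc1cc(OC)c(C)c(OC)c1O | intermediate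
7 | 2-hydroxy-3,5-dimethoxy-4-methylbenzaldehyde | O=Cc1cc(OC)c(C)c(OC)c1O | intermediate
8 | 2,3,5-trimethoxy-4-methylbenzaldehyde | O=Cc1cc(OC)c(C)c(OC)c1OC | intermediate
9 | 1-(2-methoxyethenyl)-2,3,5-trimethoxy-4-methylbenzene (E/Z mixture) | COC=Cc1cc(OC)c(C)c(OC)c1OC | intermediate
10 | 2-(2,3,5-trimethoxy-4-methylphenyl)acetaldehyde | O=CCc1cc(OC)c(C)c(OC)c1OC | intermediate
11 | 3-(dimethylamino)-2-(2,3,5-trimethoxy-4-methylphenyl)propanal (racemic, formed in situ) | CN(C)CC(C=O)c1cc(OC)c(C)c(OC)c1OC | intermediate
12 | 2-(2,3,5-trimethoxy-4-methylphenyl)prop-2-enal | C=C(C=O)c1cc(OC)c(C)c(OC)c1OC | intermediate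
13 | allylmagnesium bromide (commercial Et2O solution) | C=CC[Mg]Br | starting material
14 | (−)-B-allyldiisopinocampheylborane, Ipc from (+)-α-pinene (formed in situ) | C=CCB([C@@H]1C[C@@H]2C[C@H]([C@H]1C)C2(C)C)[C@@H]1C[C@@H]2C[C@H]([C@H]1C)C2(C)C | intermediate
15 | (3S)-2-(2,3,5-trimethoxy-4-methylphenyl)hexa-1,5-dien-3-yl diisopinocampheylborinate (formed in situ) | C=C(c1cc(OC)c(C)c(OC)c1OC)[C@H](CC=C)OB([C@@H]1C[C@@H]2C[C@H]([C@H]1C)C2(C)C)[C@@H]1C[C@@H]2C[C@H]([C@H]1C)C2(C)C | intermediate
16 | (3S)-2-(2,3,5-trimethoxy-4-methylphenyl)hexa-1,5-dien-3-ol | C=C(c1cc(OC)c(C)c(OC)c1OC)[C@H](CC=C)O | intermediate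
17 | (3S)-6-methyl-2-(2,3,5-trimethoxy-4-methylphenyl)hepta-1,5-dien-3-ol | C=C(c1cc(OC)c(C)c(OC)c1OC)[C@H](CC=C(C)C)O | intermediate
18 | angelic acid, (Z)-2-methylbut-2-enoic acid | C/C=C(/C)C(=O)O | starting material
19 | (Z)-2-methylbut-2-enoic 2,4,6-trichlorobenzoic anhydride (formed in situ) | C/C=C(/C)C(=O)OC(=O)c1c(Cl)cc(Cl)cc1Cl | intermediate
20 | (3S)-6-methyl-2-(2,3,5-trimethoxy-4-methylphenyl)hepta-1,5-dien-3-yl (Z)-2-methylbut-2-enoate | C=C(c1cc(OC)c(C)c(OC)c1OC)[C@H](CC=C(C)C)OC(=O)/C(C)=C\C | intermediate
21 | (3S)-2-(5-methoxy-4-methyl-3,6-dioxocyclohexa-1,4-dien-1-yl)-6-methylhepta-1,5-dien-3-yl (Z)-2-methylbut-2-enoate | C=C(C1=CC(=O)C(C)=C(OC)C1=O)[C@H](CC=C(C)C)OC(=O)/C(C)=C\C | target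

## Totals and risk

Total step count: 11. Longest linear sequence: 11 steps (1 → 21).

**Step 8 (asymmetric allylation).** The 2-arylacrolein 12 is polymerisation-prone and the enantioselectivity of the allylboration on this hindered α-aryl enal is not guaranteed. The fallback sets out from 12 and returns at 16, moving stereocontrol from the C–C bond formation to a ketone reduction. Compound 12 is treated with allylmagnesium bromide 13 itself (THF, −78 °C; NH4Cl quench) to give racemic 2-(2,3,5-trimethoxy-4-methylphenyl)hexa-1,5-dien-3-ol F1. This is oxidised with Dess–Martin periodinane/NaHCO3 (CH2Cl2, 0 °C) to 2-(2,3,5-trimethoxy-4-methylphenyl)hexa-1,5-dien-3-one F2, which is used at once so the β,γ-alkene does not migrate into conjugation. Reduction with (R)-Me-CBS (20 mol%) and catecholborane in toluene at −78 °C gives 16; the α-arylvinyl group acts as the large substituent, so the (R)-catalyst delivers the (S)-alcohol.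

**Step 10 (angeloylation).** The alcohol is a hindered secondary allylic one and the angelate can isomerise to the tiglate. The fallback sets out from 17 and returns at 20, building the Z-alkene on the ester instead of importing it. Compound 17 is coupled with 2-[bis(2,2,2-trifluoroethoxy)phosphoryl]propanoic acid (EDC·HCl, cat. DMAP, CH2Cl2, 0 °C → rt) to give (3S)-6-methyl-2-(2,3,5-trimethoxy-4-methylphenyl)hepta-1,5-dien-3-yl 2-[bis(2,2,2-trifluoroethoxy)phosphoryl]propanoate F3. A Still–Gennari olefination with acetaldehyde (KHMDS, 18-crown-6, THF, −78 °C) then forms the (Z)-2-methylbut-2-enoate 20 under kinetic control.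

**Step 11 (CAN oxidation).** The doubly activated allylic angelate may ionise or hydrolyse in acidic CAN, or the ester may complicate the oxidation. The fallback sets out from 17 and returns at 21, reversing the order of the last two operations. Compound 17 is oxidised first (CAN, MeCN/H2O, 0 °C) to 6-[(3S)-3-hydroxy-6-methylhepta-1,5-dien-2-yl]-2-methoxy-3-methylcyclohexa-2,5-diene-1,4-dione F4. This hydroxy-quinone is then acylated with a filtered, amine-free toluene solution of mixed anhydride 19 at 60–75 °C (no base, no DMAP, so the quinone is not exposed to amine) to give 21.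

## Further compounds

F1 | step 8 | racemic 2-(2,3,5-trimethoxy-4-methylphenyl)hexa-1,5-dien-3-ol | C=C(c1cc(OC)c(C)c(OC)c1OC)C(O)CC=C
F2 | step 8 | 2-(2,3,5-trimethoxy-4-methylphenyl)hexa-1,5-dien-3-one | C=C(c1cc(OC)c(C)c(OC)c1OC)C(=O)CC=C
F3 | step 10 | (3S)-6-methyl-2-(2,3,5-trimethoxy-4-methylphenyl)hepta-1,5-dien-3-yl 2-[bis(2,2,2-trifluoroethoxy)phosphoryl]propanoate (mixture at the phosphonate-bearing carbon) | C=C(c1cc(OC)c(C)c(OC)c1OC)[C@H](CC=C(C)C)OC(=O)C(C)P(=O)(OCC(F)(F)F)OCC(F)(F)F
F4 | step 11 | 6-[(3S)-3-hydroxy-6-methylhepta-1,5-dien-2-yl]-2-methoxy-3-methylcyclohexa-2,5-diene-1,4-dione | C=C(C1=CC(=O)C(C)=C(OC)C1=O)[C@H](CC=C(C)C)O
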